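## The problem

The target 14, octadecyl 3-(2,4-dihydroxy-3-methoxyphenyl)propanoate, is an achiral benzene with four contiguous substituents: the propanoate chain at C1, free hydroxyls at C2 and C4, a methoxy group at C3 between them, and hydrogen at C5 and C6. There is no ring fusion and no stereocentre, so the task is positional: three adjacent oxygens must stand next to the chain carbon, with the methyl group on the middle oxygen only. The chain is a saturated three-carbon tether ending in the ester of a C18 alcohol, which makes late intermediates waxy and calls for a clean, neutral end game. Three features will not survive rough treatment. The ester can be hydrolysed or transesterified. The C2 hydroxyl can close a six-membered dihydrocoumarin lactone onto the ester carbonyl, expelling octadecanol, under acid, base or long heating. The electron-rich resorcinol ring is easily oxidised and over-substituted. The feature that opens the key step is that C2(OH), C3(OMe) and C4(OH) follow one another and adjoin C1. This is the sequence carbonyl carbon, C2, C3 of a 2,3-dialkoxycyclobut-2-enone derived from squaric acid, with C5–H as the sp3 C4–H of that ring and C6 and C1 as the two carbons of an alkene attached there. Ring expansion of such a 4-alkenylcyclobutenone then has to form only the arene C1–C2 bond. The price is that the two squarate oxygens must be told apart before the arene exists: methyl on the oxygen alpha to the carbonyl, a removable group on the vinylogous one. The single stereocentre met on the way (C4 of the cyclobutenone) is racemic and disappears on aromatisation.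

## Retrosynthesis

**14 to 13.** The O–CH2Ph bond at the C4 oxygen is cut, leading back to benzyl ether 13. The C4 oxygen has to be an ether for as long as it is the vinylogous ester oxygen of a cyclobutenone. Benzyl is chosen because its removal by hydrogenolysis is neutral and leaves the ester, the methoxy group and the arene alone. The C2 hydroxyl needs no protection, since it is formed free in the ring-forming step. The forward reaction only has to be a chemoselective debenzylation.

**13 to 10 (key disconnection).** The arene C1–C2 bond is cut. Phenol 13 is traced through cyclohexadienone 12 and dienylketene 11 to the racemic 4-alkenylcyclobutenone 10. The neighbouring cut, between C1 and the chain, would lean on the directing effects of an activated arene. Cutting inside the ring makes the substitution pattern a matter of connectivity instead. Compound 10 contains no arene, only a four-membered ring and an E alkene. The forward reaction is a thermal 4π opening, 6π closure and tautomerisation, and must run without the ester or the newly formed phenol intercepting the ketene.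

**10 to 9 and 4.** The bond between ring C4 and the alkenyl carbon is cut, giving 4-chlorocyclobutenone 9 and alkenylstannane 4 for a Stille coupling. The alternative, adding an alkenyllithium to a squarate carbonyl, would leave a hydroxyl on C4, hence an extra oxygen on arene C5, and would not tolerate the ester. Cross-coupling at a C4–Cl bond delivers the required C4–H compound and splits the molecule into a ring piece of five carbons and the complete chain. The coupling must occur at C4, keep the alkene geometry and run below the temperature of ring opening.

**4 to 3 to 1 and 2.** The C–Sn bond is traced to the terminal alkyne of ester 3 (hydrostannylation), and the ester C–O bond to pent-4-ynoic acid 1 and octadecan-1-ol 2. The fatty alcohol is thus attached in the first step, on a simple fragment, and no esterification is needed once a free phenol is present.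

**9 to 8 to 6 and 7 to 5.** The C–Cl bond of 9 comes from the carbinol of 8. The C3–O(benzyl) bond of 8 is cut to give 4-hydroxy-2,3-dimethoxycyclobutenone 6 and benzyl alcohol 7. The C4–H bond of 6 comes from hydride reduction of dimethyl squarate 5. The order matters. Reducing a mixed benzyl methyl squarate would not be regioselective. Once one carbonyl of symmetric 5 has been reduced, however, the two methoxy groups differ in kind: the 3-methoxy is part of a beta-alkoxy enone and exchanges by addition–elimination, while the 2-methoxy on the alpha carbon cannot. The forward reactions are a mono-reduction, a transetherification driven by excess 7, and a chlorination that does not ionise C4.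

## Roads not taken

**Alternative 1:** The bond between arene C1 and the chain and the ester bond are cut. In the forward sense 2-methoxybenzene-1,3-diol A2 and acrylic acid A3 would combine under a strong protic acid to the lactone 7-hydroxy-8-methoxychroman-2-one A1, which would be opened with octadecan-1-ol 2 to give 14. The merits are considerable:
- A2 is symmetric, so the first substitution has no regiochemical question.
- No protecting group, tin or palladium is needed.
- The target would be reached in two steps against eight for the chosen plan, so on step economy this road is clearly better.

Its weak points are specific to the structure: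
- A1 still has an activated position ortho to its free hydroxyl, so a second hydroarylation can follow the first.
- The methoxy group flanked by two oxygens is exposed to hot strong acid.
- Opening the lactone with a solid long-chain alcohol is an equilibrium that has to be pushed with excess 2, under the same catalysis that re-closes the ring.

Against this the chosen plan sets a substitution pattern fixed by the squarate skeleton and not by arene reactivity, late steps that are neutral so the open ortho-hydroxy ester never meets acid or base, and a chain that can be varied through the stannane.

**Alternative 2:** The ring bond C3–C4 is cut at the oxidation level of a cyclohexane-1,3-dione. The keto diester dioctadecyl 4-(methoxyacetyl)heptanedioate A5 would cyclise by attack of the enolate at its methoxymethyl carbon on one of the two equivalent ester arms. This gives octadecyl 3-(3-methoxy-2,4-dioxocyclohexyl)propanoate A4, which would then be dehydrogenated to 14. The chemistry is cheap and acyclic, and the equivalence of the arms removes one selectivity question. The weak points are more serious: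
- Enolate formation must choose the methoxymethyl carbon over the methine and over the ester alpha carbons.
- A competing Dieckmann closure between the two arms also gives a six-membered ring.
- One octadecyl group is lost as the leaving alkoxide.
- The final aromatisation of a 2-alkoxy-1,3-dione needs forcing oxidative conditions that threaten the ester and the product resorcinol.

Assembling A5 regioselectively is itself several steps, so this road is not shorter. The chosen plan forms the ring directly at the arene oxidation level and needs no oxidant.

**Alternative 3:** The bond between the chain alpha carbon and the carbonyl carbon and the carbonyl–oxygen bond are cut. The vinylarene 1,3-bis(benzyloxy)-4-ethenyl-2-methoxybenzene A7, carbon monoxide A8 and 2 would combine on a palladium hydride catalyst carrying a bulky chelating diphosphine. The product, octadecyl 3-[2,4-bis(benzyloxy)-3-methoxyphenyl]propanoate A6, would be debenzylated to 14. This is convergent and atom-economic, the oxygen pattern is bought with the arene, and A6 is fully protected, so no lactone can form before the last step. In length, about six steps from A2, it is as good as or slightly better than the chosen plan. Its weak points: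
- Vinylarenes tend to give the branched 2-arylpropanoate through a benzylic palladium species, so the linear ester depends wholly on ligand control.
- The alcohol must be used in near-stoichiometric amount, not as solvent.
- Pressurised A8 is required.
- A7 needs a regioselective formylation and an olefination first.

The chosen plan has no branched or linear question and no gas under pressure, and it places every substituent by connectivity.

Key step: step 7

Assumption: stannane 4 and cyclobutenone 10 are drawn as E isomers. Any Z isomer carried along should converge on the same arene 13, since the alkene geometry is erased on aromatisation.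

## Route

Step 1
Reactants: 1 pent-4-ynoic acid; 2 octadecan-1-ol
Product: 3 octadecyl pent-4-ynoate
Conditions: 1 (1.2 equiv), TsOH·H2O (5 mol%), PhMe, reflux, Dean–Stark trap; aqueous NaHCO3 wash
Reagents that add atoms: none
Why: Fischer esterification driven by azeotropic removal of water; the slight excess of the water-soluble acid is washed out, so no fatty alcohol remains, and the terminal alkyne is inert to catalytic sulfonic acid.

Step 2
Reactants: 3 octadecyl pent-4-ynoate
Product: 4 octadecyl (4E)-5-(tributylstannyl)pent-4-enoate
Conditions: Bu3SnH (1.3 equiv), AIBN (10 mol%), PhMe, 85 °C; chromatography on Et3N-deactivated silica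
Reagents that add atoms: tributyltin hydride, CCCC[SnH](CCCC)CCCC
Why: Radical hydrostannylation; the stannyl radical adds only to the terminal alkyne carbon, and reversible addition of excess tin radical to the product should equilibrate the alkene towards the E isomer while the ester stays untouched.

Step 3
Reactants: 5 dimethyl squarate (3,4-dimethoxycyclobut-3-ene-1,2-dione)
Product: 6 4-hydroxy-2,3-dimethoxycyclobut-2-en-1-one (racemic)
Conditions: LiAlH(OtBu)3 (1.05 equiv), THF, −78 °C to −20 °C; aqueous potassium sodium tartrate, pH about 7
Reagents that add atoms: none
Why: Mono-reduction of a symmetric cyclobutenedione by a hindered hydride; the two carbonyls are equivalent, the aluminium alkoxide formed and the remaining vinylogous ester carbonyl resist a second hydride, and the neutral quench avoids acid-induced collapse to the semisquarate. The new stereocentre is racemic and is removed later.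

Step 4
Reactants: 6 4-hydroxy-2,3-dimethoxycyclobut-2-en-1-one; 7 benzyl alcohol
Product: 8 3-(benzyloxy)-4-hydroxy-2-methoxycyclobut-2-en-1-one (racemic)
Conditions: 7 (10 equiv), NaH (0.1 equiv), THF, 5 Å molecular sieves, 0 °C to rt; AcOH quench
Reagents that add atoms: none
Why: Addition–elimination transetherification of a vinylogous ester; benzyloxide adds to C3, the beta carbon of the enone, and methoxide leaves, whereas the 2-methoxy group on the alpha carbon cannot exchange. Excess 7 and trapping of methanol by the sieves drive the equilibrium.

Step 5
Reactants: 8 3-(benzyloxy)-4-hydroxy-2-methoxycyclobut-2-en-1-one
Product: 9 3-(benzyloxy)-4-chloro-2-methoxycyclobut-2-en-1-one (racemic)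
Conditions: PPh3 (1.2 equiv), CCl4 (3 equiv), CH2Cl2, 0 °C to rt
Reagents that add atoms: carbon tetrachloride, ClC(Cl)(Cl)Cl
Why: Appel reaction; the alkoxyphosphonium ion is displaced by chloride at the alpha-keto carbon C4 under neutral conditions, which avoids the acid-triggered ionisation towards the 2-oxocarbenium ion that would lose its methyl group. The chloride stays at the terminus that keeps the vinylogous ester conjugated.

Step 6
Reactants: 9 3-(benzyloxy)-4-chloro-2-methoxycyclobut-2-en-1-one; 4 octadecyl (4E)-5-(tributylstannyl)pent-4-enoate
Product: 10 octadecyl (4E)-5-[2-(benzyloxy)-3-methoxy-4-oxocyclobut-2-en-1-yl]pent-4-enoate (racemic)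
Conditions: Pd2(dba)3 (2.5 mol%), P(2-furyl)3 (10 mol%), THF, 40 °C; aqueous KF work-up
Reagents that add atoms: none
Why: Stille coupling of a 4-chlorocyclobutenone; the allylic, alpha-keto C–Cl bond adds readily to zerovalent palladium, the alkenyl group is transferred from tin with retention of geometry, and reductive elimination at C4 restores the conjugated vinylogous ester. The temperature is held below that of ring opening so that 10 can be isolated; its stereocentre is racemic.

Step 7
Reactants: 10 octadecyl (4E)-5-[2-(benzyloxy)-3-methoxy-4-oxocyclobut-2-en-1-yl]pent-4-enoate
Product: 13 octadecyl 3-[4-(benzyloxy)-2-hydroxy-3-methoxyphenyl]propanoate, via dienylketene 11 (not isolated), via cyclohexadienone 12 (not isolated)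
Conditions: PhMe (0.01 M, degassed), 100 °C, Ar
Reagents that add atoms: none
Why: Thermal conrotatory 4π opening of the C1–C4 bond of 10 gives dienylketene 11; in the isomer with the ketene carbon and the alkenyl group cis about the former C3=C4 bond, a disrotatory 6π electrocyclisation joins the ketene carbon to the distal alkene carbon, which forms the arene C1–C2 bond and closes the only new ring, the six-membered carbocycle of cyclohexadienone 12. Tautomerisation of 12 to phenol 13 is irreversible and removes the one transient stereocentre, so no stereocentre has to be controlled. The closest known reaction type is the ring expansion of 4-alkenylcyclobutenones to phenols that ends the Danheiser benzannulation and the Moore rearrangement. Regiochemistry is fixed by connectivity: the ketene carbon becomes C2 with its free hydroxyl, the methoxy and benzyloxy carbons become C3 and C4, the ring CH becomes C5, and the alkene carbons become C6 and the chain-bearing C1. The selectivity needed is inward rotation of the alkenyl group at C4; it is secured by reversibility, since the outward-rotated ketene can only re-close to 10 while the inward-rotated one is drained by cyclisation and aromatisation. The two alkoxy donors should ease ring opening so that about 100 °C suffices, and high dilution keeps the new phenol from acylating ketene that has not yet cyclised.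

Step 8
Reactants: 13 octadecyl 3-[4-(benzyloxy)-2-hydroxy-3-methoxyphenyl]propanoate
Product: 14 octadecyl 3-(2,4-dihydroxy-3-methoxyphenyl)propanoate
Conditions: H2 (1 atm), Pd/C (10 wt%), EtOAc, rt
Reagents that add atoms: none
Why: Hydrogenolysis of an aryl benzyl ether over Pd/C; the conditions are neutral and free of alcohol solvent, so the ester, the methoxy group and the arene should be untouched and the ortho-hydroxy ester has no catalyst for lactonisation.

## Compound list

1 | pent-4-ynoic acid | C#CCCC(=O)O | starting material
2 | octadecan-1-ol | CCCCCCCCCCCCCCCCCCO | starting material
3 | octadecyl pent-4-ynoate | CCCCCCCCCCCCCCCCCCOC(=O)CCC#C | intermediate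
4 | octadecyl (4E)-5-(tributylstannyl)pent-4-enoate | CCCCCCCCCCCCCCCCCCOC(=O)CC/C=C/[Sn](CCCC)(CCCC)CCCC | intermediate
5 | dimethyl squarate (3,4-dimethoxycyclobut-3-ene-1,2-dione) | COC1=C(OC)C(=O)C1=O | starting material
6 | 4-hydroxy-2,3-dimethoxycyclobut-2-en-1-one (racemic) | COC1=C(OC)C(O)C1=O | intermediate
7 | benzyl alcohol | OCc1ccccc1 | starting material
8 | 3-(benzyloxy)-4-hydroxy-2-methoxycyclobut-2-en-1-one (racemic) | COC1=C(OCc2ccccc2)C(O)C1=O | intermediate
9 | 3-(benzyloxy)-4-chloro-2-methoxycyclobut-2-en-1-one (racemic) | COC1=C(OCc2ccccc2)C(Cl)C1=O | intermediate
10 | octadecyl (4E)-5-[2-(benzyloxy)-3-methoxy-4-oxocyclobut-2-en-1-yl]pent-4-enoate (racemic) | CCCCCCCCCCCCCCCCCCOC(=O)CC/C=C/C1C(=O)C(OC)=C1OCc1ccccc1 | intermediate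
11 | octadecyl (4E,6E)-7-(benzyloxy)-8-methoxy-9-oxonona-4,6,8-trienoate (dienylketene, ketene carbon cis to the alkenyl group) | CCCCCCCCCCCCCCCCCCOC(=O)CC/C=C/C=C(OCc1ccccc1)\C(OC)=C=O | intermediate
12 | octadecyl 3-[4-(benzyloxy)-3-methoxy-2-oxocyclohexa-3,5-dien-1-yl]propanoate (racemic) | CCCCCCCCCCCCCCCCCCOC(=O)CCC1C=CC(OCc2ccccc2)=C(OC)C1=O | intermediate
13 | octadecyl 3-[4-(benzyloxy)-2-hydroxy-3-methoxyphenyl]propanoate | CCCCCCCCCCCCCCCCCCOC(=O)CCc1ccc(OCc2ccccc2)c(OC)c1O | intermediate
14 | octadecyl 3-(2,4-dihydroxy-3-methoxyphenyl)propanoate | CCCCCCCCCCCCCCCCCCOC(=O)CCc1ccc(O)c(OC)c1O | target

## Step count and risks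

Total step count: 8. Longest linear sequence: 6 steps (steps 3 to 8, from dimethyl squarate 5). The stannane branch (steps 1 and 2) joins at step 6.

**Step 7 (key step).** The ring expansion itself is a reliable reaction type. The likely trouble is ester scrambling in the hot solution. The phenol of 13 may acylate ketene that has not yet cyclised, or attack its own ester carbonyl with loss of octadecanol. Traces of water can also drain the outward-rotated ketene as a dienoic acid. Fallback, from 10 back to 13: the lactone is accepted as a resting point. After thermolysis of 10, catalytic TsOH in dilute toluene would drive all material to 7-(benzyloxy)-8-methoxychroman-2-one F1, releasing 2. F1, free of the fatty chain and easy to purify, would then be re-opened with excess 2 (catalytic TsOH, concentrated solution or melt at about 60 °C) to return to 13.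

**Step 4.** The exchange is an equilibrium run on a substrate with a free alpha-ketol. Incomplete conversion is likely. The C4 alkoxide may add to C3 of another molecule and oligomerise. Base-induced ketol transposition would erode the regiochemical purity. Fallback, from 6 back to 8: the vinylogous ester would be saponified irreversibly with CsOH (1 equiv, aqueous THF, 0 °C) to the caesium salt of 3,4-dihydroxy-2-methoxycyclobut-2-en-1-one F2. Its enolate is a symmetric 1,3-dione anion in which both oxygens are related by the plane through C2 and C4. O-Alkylation with benzyl bromide in DMF therefore gives 8 whichever oxygen reacts.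

**Step 5.** The chloride has a methoxy donor at C2, so ionisation of C4 during or after its formation may lead to loss of the methyl group as chloromethane and formation of a cyclobutenedione. Transient attack of chloride at C2 is a related leak. Fallback, from 8 back to 10: the carbinol would be acetylated (Ac2O, pyridine, catalytic DMAP) to 3-(benzyloxy)-2-methoxy-4-oxocyclobut-2-en-1-yl acetate F3. This less ionisable allylic ester would be coupled directly with 4 under allylic-acetate Stille conditions (Pd2(dba)3, LiCl, DMF, rt), bypassing 9.

**Step 6.** Three things may go wrong: slow transmetalation with protodestannylation of 4, reductive elimination at the wrong terminus (C2) of the allyl–palladium intermediate, and ring opening of 10 before isolation. The last is harmless if the mixture is simply heated on to 13. Fallback, from 3 back to 10: hydrozirconation of alkyne 3 with Cp2Zr(H)Cl (THF, rt) would give octadecyl (4E)-5-[chlorobis(cyclopentadienyl)zirconio]pent-4-enoate F4, used without isolation. Palladium-catalysed coupling of F4 with 9 (Pd(PPh3)4, THF, rt) is a tin-free, more nucleophilic Negishi-type variant that also fixes the E geometry by syn addition.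

## Further compounds

F1 | step 7 | 7-(benzyloxy)-8-methoxychroman-2-one | COc1c(OCc2ccccc2)ccc2CCC(=O)Oc12
F2 | step 4 | 3,4-dihydroxy-2-methoxycyclobut-2-en-1-one (racemic) | COC1=C(O)C(O)C1=O
F3 | step 5 | 3-(benzyloxy)-2-methoxy-4-oxocyclobut-2-en-1-yl acetate (racemic) | COC1=C(OCc2ccccc2)C(OC(C)=O)C1=O
F4 | step 6 | octadecyl (4E)-5-[chlorobis(cyclopentadienyl)zirconio]pent-4-enoate | [CH-]1C=CC=C1.[CH-]1C=CC=C1.CCCCCCCCCCCCCCCCCCOC(=O)CC/C=C/[Zr+2]Cl
A1 | alternative 1 | 7-hydroxy-8-methoxychroman-2-one | COc1c(O)ccc2CCC(=O)Oc12
A2 | alternative 1 | 2-methoxybenzene-1,3-diol | COc1c(O)cccc1O
A3 | alternative 1 | acrylic acid | C=CC(=O)O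
A4 | alternative 2 | octadecyl 3-(3-methoxy-2,4-dioxocyclohexyl)propanoate (mixture of tautomers and diastereomers) | CCCCCCCCCCCCCCCCCCOC(=O)CCC1CCC(=O)C(OC)C1=O
A5 | alternative 2 | dioctadecyl 4-(methoxyacetyl)heptanedioate | COCC(=O)C(CCC(=O)OCCCCCCCCCCCCCCCCCC)CCC(=O)OCCCCCCCCCCCCCCCCCC
A6 | alternative 3 | octadecyl 3-[2,4-bis(benzyloxy)-3-methoxyphenyl]propanoate | CCCCCCCCCCCCCCCCCCOC(=O)CCc1ccc(OCc2ccccc2)c(OC)c1OCc1ccccc1
A7 | alternative 3 | 1,3-bis(benzyloxy)-4-ethenyl-2-methoxybenzene | C=Cc1ccc(OCc2ccccc2)c(OC)c1OCc1ccccc1
A8 | alternative 3 | carbon monoxide | [C-]#[O+]
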